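The benzene ring is built last. Its 1,3-dihydroxy-5-alkyl pattern (OH on C1 and C3, H on C2, C4 and C6, the C17 chain on C5) is that of a decarboxylated tetraketide, so C5 is treated as the acyl carbon of an (S)-17-hydroxyoctadecanoyl unit and the other five ring carbons as acetate carbons. One base-mediated aldol condensation of a 6-(2,4-dioxoalkyl)-1,3-dioxin-4-one, a masked 3,5,7-triketo acid, forms the C5–C6 ring bond and aromatises in the same operation; saponification and decarboxylation then remove the temporary carboxyl on C6. The precursor is assembled by Claisen condensation of a silyl-protected C18 Weinreb amide with an acetyl-dioxinone dianion.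

Key step: step 9

Assumption: compounds 1, 4 and 9 and all reagents are purchased; lithium enolates generated before the electrophile is added are counted as non-isolated intermediates.

Step 1
Reactants: 1 15-pentadecanolide
Product: 2 15-hydroxy-N-methoxy-N-methylpentadecanamide
Conditions: MeNH(OMe)·HCl (3 equiv), AlMe3 (3 equiv), CH2Cl2, 0 °C to rt; cold 0.5 M HCl work-up
Reagents that add atoms: N,O-dimethylhydroxylamine hydrochloride, CNOC.Cl
Why: Weinreb aminolysis of a lactone: the chloro(methyl)aluminium amide formed in the flask opens the unstrained 16-membered lactone like an ordinary ester, so the Weinreb amide and the free primary alcohol should arise in one operation.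

Step 2
Reactants: 2 15-hydroxy-N-methoxy-N-methylpentadecanamide
Product: 3 N-methoxy-N-methyl-15-oxopentadecanamide
Conditions: 2,2,6,6-tetramethylpiperidin-1-oxyl (TEMPO, 0.1 equiv), PhI(OAc)2 (1.1 equiv), CH2Cl2, rt
Reagents that add atoms: none
Why: Oxoammonium (TEMPO) oxidation with PhI(OAc)2 as terminal oxidant takes a primary alcohol to the aldehyde without over-oxidation in the absence of water and does not affect the Weinreb amide.

Step 3
Reactants: 3 N-methoxy-N-methyl-15-oxopentadecanamide; 4 1-(triphenylphosphoranylidene)propan-2-one
Product: 5 (E)-N-methoxy-N-methyl-17-oxooctadec-15-enamide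
Conditions: 4 (1.5 equiv), toluene, 80 °C
Reagents that add atoms: none
Why: Wittig olefination with a ketone-stabilised ylide, which reacts only with the aldehyde, gives the E-enone under thermodynamic control and completes the C18 chain from 15 plus 3 carbons.

Step 4
Reactants: 5 (E)-N-methoxy-N-methyl-17-oxooctadec-15-enamide
Product: 6 (S,E)-17-hydroxy-N-methoxy-N-methyloctadec-15-enamide
Conditions: (R)-2-methyl-CBS-oxazaborolidine [(3aR)-1-methyl-3,3-diphenyltetrahydro-1H,3H-pyrrolo[1,2-c][1,3,2]oxazaborole, C18H20BNO, 0.2 equiv], catecholborane (1.8 equiv), toluene, −78 °C; MeOH quench, aq NaOH wash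
Reagents that add atoms: none
Why: Corey–Bakshi–Shibata reduction: the ketone oxygen binds to the ring boron anti to the larger alkenyl substituent and hydride passes from the nitrogen-bound catecholborane to the exposed face through a six-membered transition state, so with alkenyl as the large and methyl as the small group the (R)-catalyst should give the (S)-carbinol, while the Weinreb amide is inert to catecholborane at this temperature.

Step 5
Reactants: 6 (S,E)-17-hydroxy-N-methoxy-N-methyloctadec-15-enamide
Product: 7 (S,E)-17-(tert-butyldimethylsilyloxy)-N-methoxy-N-methyloctadec-15-enamide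
Conditions: TBSCl (1.3 equiv), imidazole (2.5 equiv), DMF, rt
Reagents that add atoms: tert-butyldimethylsilyl chloride, CC(C)(C)[Si](C)(C)Cl
Why: Imidazole-promoted silylation of a secondary alcohol (TBS ether formation), placed before the hydrogenation so that the allylic carbinol cannot isomerise to the methyl ketone on the metal surface and is already masked for the later dianion chemistry.

Step 6
Reactants: 7 (S,E)-17-(tert-butyldimethylsilyloxy)-N-methoxy-N-methyloctadec-15-enamide
Product: 8 (S)-17-(tert-butyldimethylsilyloxy)-N-methoxy-N-methyloctadecanamide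
Conditions: H2 (1 atm), 5% Pt/C, EtOAc, rt
Reagents that add atoms: none
Why: Heterogeneous catalytic hydrogenation of the disubstituted alkene, where platinum in a non-protic solvent keeps allylic C–O hydrogenolysis low and leaves the N–O bond of the Weinreb amide and the silyl ether intact, so the carbinol carbon, which is not touched, remains (S).

Step 7
Reactants: 9 2,2,6-trimethyl-4H-1,3-dioxin-4-one
Product: 11 2,2-dimethyl-6-(2-oxopropyl)-4H-1,3-dioxin-4-one, via lithium dienolate 10 (not isolated)
Conditions: LiN(SiMe3)2 (1.0 equiv), THF, −78 °C; AcCl (0.5 equiv), −78 °C; aq NH4Cl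
Reagents that add atoms: acetyl chloride, CC(=O)Cl
Why: Vinylogous Claisen-type C-acylation: deprotonation of the 6-methyl group gives the extended dienolate 10, which is acylated at its γ-carbon by acetyl chloride at low temperature, and because the product is more acidic than 9 half of the dienolate serves as base, hence acetyl chloride as the limiting reagent.

Step 8
Reactants: 8 (S)-17-(tert-butyldimethylsilyloxy)-N-methoxy-N-methyloctadecanamide; 11 2,2-dimethyl-6-(2-oxopropyl)-4H-1,3-dioxin-4-one
Product: 13 (S)-6-[20-(tert-butyldimethylsilyloxy)-2,4-dioxohenicosyl]-2,2-dimethyl-4H-1,3-dioxin-4-one, via dilithium dianion 12 (not isolated)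
Conditions: 11 (2.5 equiv), LiN(i-Pr)2 (5.0 equiv), THF, −78 °C; then 8 (1.0 equiv) in THF, −78 to −40 °C; 1 M HCl to pH 4; product used promptly
Reagents that add atoms: none
Why: Crossed Claisen condensation of a 1,3-dicarbonyl dianion: the second deprotonation places the most reactive carbanion on the terminal methyl group of 11, which adds to the Weinreb amide to give a chelated tetrahedral intermediate that cannot accept a second nucleophile and releases the ketone only on quench, while the excess dianion absorbs the acidic proton of the product and the silyl ether is inert to amide bases.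

Step 9
Reactants: 13 (S)-6-[20-(tert-butyldimethylsilyloxy)-2,4-dioxohenicosyl]-2,2-dimethyl-4H-1,3-dioxin-4-one
Product: 15 (S)-5-[16-(tert-butyldimethylsilyloxy)heptadecyl]-7-hydroxy-2,2-dimethyl-4H-benzo[d][1,3]dioxin-4-one, via aldol adduct 14 (not isolated)
Conditions: Et3N (5 equiv), CH2Cl2, rt
Reagents that add atoms: none
Why: Et3N enolises the doubly activated methylene between the dioxinone and the first side-chain ketone, and the extended enolate attacks the chain-bearing ketone (C7 of the tetraketide) through dioxinone C5 (tetraketide C2) to give aldol adduct 14, which loses water and enolises its remaining ring ketone to the phenol, irreversibly. The closest known reaction type is the base-mediated cycloaromatisation of 6-(2,4-dioxoalkyl)-1,3-dioxin-4-ones to isopropylidene-protected 6-alkyl-β-resorcylates, the laboratory counterpart of the aldol cyclisation in alkylresorcylic acid biosynthesis. The single new C–C bond (C4a–C5 of 15, later C5–C6 of the resorcinol) closes the six-membered carbocycle in a 6-(enolexo)-exo-trig aldol mode, and this ring becomes the benzene ring fused to the dioxinone. No lasting stereocentre is formed, since the carbinol of 14 disappears on dehydration, and the remote (S)-silyloxy carbon is not involved. The step needs C2-to-C7 carbon cyclisation in preference to O-cyclisation to a 4-pyranone or aldol closure onto C3, and the dioxinone secures this by holding C1 and C3 as an ester and an enol ether carbon that cannot act as electrophiles, while a mild amine base in a non-polar solvent favours C- over O-attack.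

Step 10
Reactants: 15 (S)-5-[16-(tert-butyldimethylsilyloxy)heptadecyl]-7-hydroxy-2,2-dimethyl-4H-benzo[d][1,3]dioxin-4-one
Product: 16 (S)-6-[16-(tert-butyldimethylsilyloxy)heptadecyl]-2,4-dihydroxybenzoic acid
Conditions: 2 M aq KOH, 1,4-dioxane, 80 °C; then 1 M HCl at 0 °C to pH 3; acid used crude
Reagents that add atoms: potassium hydroxide (aqueous), [K+].[OH-]
Why: Saponification of the aryl ester of the isopropylidene ketal: hydroxide adds to the C4 carbonyl and the expelled hemiketal alkoxide collapses to acetone and the phenoxide, the silyl ether tolerates aqueous base, and cold acidification limits premature loss of CO2, which would in any case only anticipate the next step.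

Step 11
Reactants: 16 (S)-6-[16-(tert-butyldimethylsilyloxy)heptadecyl]-2,4-dihydroxybenzoic acid
Product: 18 hansfordiol A (5-[(16S)-16-hydroxyheptadecyl]benzene-1,3-diol), via desilylated hydroxy acid 17 (not isolated)
Conditions: 2 M aq HCl/1,4-dioxane (1:4), N2, 90 °C
Reagents that add atoms: none
Why: Acid-mediated desilylation followed by protodecarboxylation of a β-resorcylic acid: with OH groups ortho and para to the carboxyl-bearing carbon the ring is protonated at the ipso position and loses CO2, as in the conversion of olivetolic acid into olivetol, while the unactivated secondary alcohol does not ionise in dilute acid, so the (S) centre is retained.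

Compound list
1 | 15-pentadecanolide (oxacyclohexadecan-2-one) | O=C1CCCCCCCCCCCCCCO1 | starting material
2 | 15-hydroxy-N-methoxy-N-methylpentadecanamide | CON(C)C(=O)CCCCCCCCCCCCCCO | intermediate
3 | N-methoxy-N-methyl-15-oxopentadecanamide | CON(C)C(=O)CCCCCCCCCCCCCC=O | intermediate
4 | 1-(triphenylphosphoranylidene)propan-2-one | CC(=O)C=P(c1ccccc1)(c1ccccc1)c1ccccc1 | starting material
5 | (E)-N-methoxy-N-methyl-17-oxooctadec-15-enamide | CON(C)C(=O)CCCCCCCCCCCCC/C=C/C(C)=O | intermediate
6 | (S,E)-17-hydroxy-N-methoxy-N-methyloctadec-15-enamide | C[C@H](O)/C=C/CCCCCCCCCCCCCC(=O)N(C)OC | intermediate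
7 | (S,E)-17-(tert-butyldimethylsilyloxy)-N-methoxy-N-methyloctadec-15-enamide | C[C@H](O[Si](C)(C)C(C)(C)C)/C=C/CCCCCCCCCCCCCC(=O)N(C)OC | intermediate
8 | (S)-17-(tert-butyldimethylsilyloxy)-N-methoxy-N-methyloctadecanamide | C[C@H](O[Si](C)(C)C(C)(C)C)CCCCCCCCCCCCCCCC(=O)N(C)OC | intermediate
9 | 2,2,6-trimethyl-4H-1,3-dioxin-4-one | CC1=CC(=O)OC(C)(C)O1 | starting material
10 | lithium 2,2-dimethyl-6-methylidene-6H-1,3-dioxin-4-olate (lithium dienolate of 9, formed in the flask, not isolated) | C=C1C=C(O[Li])OC(C)(C)O1 | intermediate
11 | 2,2-dimethyl-6-(2-oxopropyl)-4H-1,3-dioxin-4-one | CC(=O)CC1=CC(=O)OC(C)(C)O1 | intermediate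
12 | dilithium 2,2-dimethyl-6-(2-oxidoprop-2-en-1-ylidene)-6H-1,3-dioxin-4-olate (dianion of 11, formed in the flask, not isolated) | C=C(O[Li])C=C1C=C(O[Li])OC(C)(C)O1 | intermediate
13 | (S)-6-[20-(tert-butyldimethylsilyloxy)-2,4-dioxohenicosyl]-2,2-dimethyl-4H-1,3-dioxin-4-one | C[C@H](O[Si](C)(C)C(C)(C)C)CCCCCCCCCCCCCCCC(=O)CC(=O)CC1=CC(=O)OC(C)(C)O1 | intermediate
14 | 5-[(16S)-16-(tert-butyldimethylsilyloxy)heptadecyl]-5-hydroxy-2,2-dimethyl-5,6-dihydro-4H-benzo[d][1,3]dioxine-4,7(8H)-dione (both C5 epimers, formed in the flask, not isolated) | C[C@H](O[Si](C)(C)C(C)(C)C)CCCCCCCCCCCCCCCC1(O)CC(=O)CC2=C1C(=O)OC(C)(C)O2 | intermediate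
15 | (S)-5-[16-(tert-butyldimethylsilyloxy)heptadecyl]-7-hydroxy-2,2-dimethyl-4H-benzo[d][1,3]dioxin-4-one | C[C@H](O[Si](C)(C)C(C)(C)C)CCCCCCCCCCCCCCCc1cc(O)cc2OC(C)(C)OC(=O)c12 | intermediate
16 | (S)-6-[16-(tert-butyldimethylsilyloxy)heptadecyl]-2,4-dihydroxybenzoic acid | C[C@H](O[Si](C)(C)C(C)(C)C)CCCCCCCCCCCCCCCc1cc(O)cc(O)c1C(=O)O | intermediate
17 | (S)-2,4-dihydroxy-6-(16-hydroxyheptadecyl)benzoic acid (formed in the flask, not isolated) | C[C@H](O)CCCCCCCCCCCCCCCc1cc(O)cc(O)c1C(=O)O | intermediate
18 | hansfordiol A, 5-[(16S)-16-hydroxyheptadecyl]benzene-1,3-diol | C[C@H](O)CCCCCCCCCCCCCCCc1cc(O)cc(O)c1 | target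

Total step count: 11.
Longest linear sequence: 10 steps (1 to 18 through steps 1–6 and 8–11); step 7 is a one-step side branch.

Steps most likely to fail

Step 8. Proton transfer from the acidic product, or poor solubility of the waxy amide at −78 °C, may quench the dianion faster than it is acylated, and the diketo-dioxinone may cyclise or decompose during purification. The fallback replaces the acylation by an aldol addition and an oxidation and sets out from 8. Reduction with i-Bu2AlH in THF at −78 °C should give (S)-17-(tert-butyldimethylsilyloxy)octadecanal F1. This far more electrophilic aldehyde is added to dianion 12 at −78 °C to give the β-hydroxy ketone 6-[(20S)-20-(tert-butyldimethylsilyloxy)-4-hydroxy-2-oxohenicosyl]-2,2-dimethyl-4H-1,3-dioxin-4-one F2 as a mixture of carbinol epimers. Oxidation with Dess–Martin periodinane (1,1,1-triacetoxy-1,1-dihydro-1,2-benziodoxol-3(1H)-one) in CH2Cl2 then returns to the route at 13.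

Step 4. Facial discrimination between the methyl group and the unbranched alkenyl group may be insufficient, and uncatalysed catecholborane may compete by conjugate reduction; the enantiomeric purity and sense of 6 should be checked by Mosher ester analysis before the material is carried on. The fallback buys the stereocentre and sets out from 3. Methylenation with Ph3P=CH2 (from Ph3PCH3Br and KN(SiMe3)2, THF, −78 to 0 °C) should give N-methoxy-N-methylhexadec-15-enamide F3. Cross-metathesis of this terminal alkene with commercial (S)-but-3-en-2-ol (C[C@H](O)C=C, 3 equiv) and second-generation Grubbs catalyst, RuCl2(=CHPh)(PCy3)(H2IMes), in CH2Cl2 at 40 °C should give the E-allylic alcohol with the configuration fixed by the purchased alcohol, and returns to the route at 6.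

Step 9. O-cyclisation of the enolised 1,3-diketone to a 4-pyranone may compete, or the sequence may stall at the aldol adduct without dehydration. The fallback opens the dioxinone before the ring closure and sets out from 13. Heating in toluene at 110 °C with methanol causes retro-[4+2] loss of acetone, and the acylketene is trapped as methyl (23S)-23-(tert-butyldimethylsilyloxy)-3,5,7-trioxotetracosanoate F4. Cs2CO3 in MeOH, followed by acidification with AcOH, effects aldol aromatisation of the open triketo ester to methyl (S)-6-[16-(tert-butyldimethylsilyloxy)heptadecyl]-2,4-dihydroxybenzoate F5. Saponification with aq KOH in dioxane at 90 °C then returns to the route at 16.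

Further compounds
F1 | step 8 | (S)-17-(tert-butyldimethylsilyloxy)octadecanal | C[C@H](O[Si](C)(C)C(C)(C)C)CCCCCCCCCCCCCCCC=O
F2 | step 8 | 6-[(20S)-20-(tert-butyldimethylsilyloxy)-4-hydroxy-2-oxohenicosyl]-2,2-dimethyl-4H-1,3-dioxin-4-one (carbinol epimers) | C[C@H](O[Si](C)(C)C(C)(C)C)CCCCCCCCCCCCCCCC(O)CC(=O)CC1=CC(=O)OC(C)(C)O1
F3 | step 4 | N-methoxy-N-methylhexadec-15-enamide | CON(C)C(=O)CCCCCCCCCCCCCC=C
F4 | step 9 | methyl (23S)-23-(tert-butyldimethylsilyloxy)-3,5,7-trioxotetracosanoate | C[C@H](O[Si](C)(C)C(C)(C)C)CCCCCCCCCCCCCCCC(=O)CC(=O)CC(=O)CC(=O)OC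
F5 | step 9 | methyl (S)-6-[16-(tert-butyldimethylsilyloxy)heptadecyl]-2,4-dihydroxybenzoate | C[C@H](O[Si](C)(C)C(C)(C)C)CCCCCCCCCCCCCCCc1cc(O)cc(O)c1C(=O)OC
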